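The 1,3-dioxolane of the 6,8-dioxabicyclo[3.2.1]octane core (C1–O8–C5–O6–C7; C5 ketal carbon, C7 hexyl carbon) is read as a cis-epoxide (C1, C7, O6). Into its C1–O6 bond the C5=O8 carbonyl of a symmetric cyclohexane-1,3-dione has been inserted. In one operation silyl triflate converts epoxy-dione 7 into bridged ketal 9: two rings, inversion at C1, C5 fixed by the tether, and a regiodefined silyl enol ether. Dehydrogenation gives a levoglucosenone-like enone. Triacetic acid lactone adds anti to the O6–C7 bridge and closes the hemiketal (three stereocentres). The locked chair then directs the final hydroxylation. Only the epoxide needs a chiral catalyst.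

Key step: step 4

Remark (locants): the core is numbered as 6,8-dioxabicyclo[3.2.1]octane: C1 O–CH bridgehead, C2 CH2, C3 CH bearing the pyrone, C4 ring-fusion CH, C5 ketal carbon, O6, C7 hexyl-bearing CH, O8. The fused cyclohexane runs C4–C9 (hemiketal carbon)–C10 (CHOH)–C11–C12–C5.
Remark (assumption): 1, 4 and 11 are taken as catalogue compounds, and the antipode of the epoxidation ligand is chosen by correlation so that 2 is the (3R,4S) enantiomer.

Step 1
Reactants: 1 (Z)-dec-3-en-1-ol
Product: 2 (3R,4S)-cis-3,4-epoxydecan-1-ol = 2-[(2R,3S)-3-hexyloxiran-2-yl]ethan-1-ol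
Conditions: VO(Oi-Pr)3 (1 mol %), C2-symmetric bishydroxamic acid ligand derived from trans-1,2-diaminocyclohexane (2 mol %), cumene hydroperoxide, toluene, 0 °C → rt
Reagents that add atoms: cumene hydroperoxide CC(C)(OO)c1ccccc1
Why: Hydroxyl-directed vanadium–bishydroxamic acid asymmetric epoxidation of a Z-homoallylic alcohol: suprafacial O-transfer keeps the cis geometry and the ligand antipode selects the alkene face, which sets both epoxide carbons (3R,4S), the only catalyst-set stereochemistry of the route.

Step 2
Reactants: 2 (3R,4S)-cis-3,4-epoxydecan-1-ol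
Product: 3 (2S,3R)-2-hexyl-3-(2-iodoethyl)oxirane
Conditions: I2, PPh3, imidazole, CH2Cl2, 0 °C
Reagents that add atoms: iodine II
Why: Appel-type iodination (SN2 at the primary alkoxyphosphonium carbon), buffered by imidazole, should leave the 1,2-dialkyl epoxide and its two stereocentres untouched.

Step 3
Reactants: 3 (2S,3R)-2-hexyl-3-(2-iodoethyl)oxirane; 4 1,5-dimethoxycyclohexa-1,4-diene
Product: 7 2-{2-[(2R,3S)-3-hexyloxiran-2-yl]ethyl}-3-hydroxycyclohex-2-en-1-one (enol form of the 2-alkylcyclohexane-1,3-dione), via lithiated diene 5 (not isolated), via alkylated bis(enol ether) 6 (not isolated)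
Conditions: 4, t-BuLi, THF–DMPU, −78 °C; 3, −78 → −30 °C; then 0.02 M aq HCl–THF, 0 °C, minutes; pH 6 phosphate buffer; used promptly
Reagents that add atoms: water O
Why: The cyclohexadienyl anion is alkylated at its central carbon by SN2 on the primary iodide (far faster at −78 °C than attack on a dialkyl epoxide), and the two simple enol ethers are then hydrolysed under specific-acid catalysis, whose C-protonation is orders of magnitude faster than acid opening of the epoxide, so the C-alkylated dione should result with no stereocentre touched.

Step 4
Reactants: 7 epoxy-dione (enol form)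
Product: 9 bridged ketal TMS enol ether [(1S,5R,7S)-7-exo-hexyl-6,8-dioxabicyclo[3.2.1]octane fused at C4–C5 to a cyclohexene; C4=C9 double bond; OSiMe3 on C9], via vinylogous silyl ester 8 (not isolated)
Conditions: 2,6-lutidine (1.1 equiv), TMSOTf (1.3 equiv), CH2Cl2, −78 → −40 °C; Et3N quench, non-aqueous work-up, carried on crude
Reagents that add atoms: trimethylsilyl triflate C[Si](C)(C)OS(=O)(=O)C(F)(F)F
Why: Lutidine/TMSOTf first silylates the vinylogous acid (either oxygen, the dione being symmetric) to 8, whose enone oxygen (future O8) is the only strong internal nucleophile; excess TMSOTf then silylates the oxirane oxygen and O8 attacks C1 from the rear, breaking C1–O6 (6-exo-tet closure of the tetrahydropyran). The silyloxy-stabilised vinylogous oxocarbenium ion so formed has no hydrogen on C4 to lose and is captured at C5 by O6 with return of Me3Si+ to triflate (5-exo-trig on the C5=C4 resonance form), so C5=O8 ends up inserted into the C1–O6 bond and the three-membered ring (C1, C7, O6) becomes the five-membered ring C1–O8–C5–O6–C7. The closest known reaction types are the Lewis-acid or thermal rearrangement of δ,ε-epoxy ketones to 6,8-dioxabicyclo[3.2.1]octanes and silyl-triflate (Noyori-type) ketalisation with silyl ethers. C1 is set by SN2 inversion (R to S), C7 is untouched so that the cis-epoxide maps onto the exo-hexyl (threo) ketal, and C5 is fixed because the two-atom O6–C7 tether can reach only one face of the planar cation. The step needs attack at C1 rather than C7 and O- rather than C-alkylation: the six-membered exo transition state allows the collinear O8···C1–O6 geometry that the seven-membered endo one lacks, and the nucleophilic carbon C4 could only form a four- or five-membered carbocycle. It also leaves the enol ether regiodefined at C4=C9, which encodes the position of the later enone.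

Step 5
Reactants: 9 bridged ketal TMS enol ether
Product: 10 bridged ketal enone (same 1S,5R,7S core; C9 ketone; C3=C4 double bond inside the pyran ring)
Conditions: DDQ (1.1 equiv), 2,4,6-collidine, CH2Cl2, 0 °C → rt; aq NaHCO3 work-up
Reagents that add atoms: none
Why: DDQ dehydrogenation of a silyl enol ether: hydride is abstracted from C3, the only allylic C–H that gives a silyloxy-stabilised allyl cation, and loss of the silyl group gives the s-cis enone with C1, C5 and C7 unaffected.

Step 6
Reactants: 10 bridged ketal enone; 11 4-hydroxy-6-methyl-2H-pyran-2-one (triacetic acid lactone)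
Product: 13 10-deoxytrichopsistide B (target skeleton with CH2 at C10; all other stereocentres as in 15), via open keto-pyronol adduct 12 (not isolated)
Conditions: 11 (1.2 equiv), Et3N (10 mol %), MeCN, rt
Reagents that add atoms: none
Why: This is an amine-catalysed Michael addition/hemiketalisation of a cyclic vinylogous acid to an enone (as for 4-hydroxycoumarins): pyrone C3 attacks core C3 on the face anti to the O6–C7 bridge (levoglucosenone-type shielding), the labile C4–H settles cis to C3–H because only this fusion keeps C2 pseudo-axial on the new dihydropyran and away from the lactone C=O (A1,3 strain), and the 4-OH closes on C9 to the anomerically favoured axial hemiketal.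

Step 7
Reactants: 13 10-deoxytrichopsistide B
Product: 15 trichopsistide B, via dipotassium enolate pyronate 14 (not isolated)
Conditions: KHMDS (2.1 equiv), THF, −78 °C; 3-phenyl-2-(phenylsulfonyl)oxaziridine (1.1 equiv), −78 °C; AcOH, −78 °C → rt
Reagents that add atoms: 3-phenyl-2-(phenylsulfonyl)oxaziridine O=S(=O)(N1OC1c1ccccc1)c1ccccc1
Why: This is a Davis oxaziridine hydroxylation of a kinetic enolate: the first equivalent of base opens the hemiketal to ketone plus pyronate, the second removes the unhindered axial C10–H rather than the buried C4–H, and because the rigid pyran chair (C12 equatorial, C9 axial) locks the cyclohexanone in one chair, oxygen is delivered axially through the staggered chair-like transition state on the face syn to C4–H (10R), after which acidification re-closes the hemiketal.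

Compound list
1 | (Z)-dec-3-en-1-ol | CCCCCC/C=C\CCO | starting material
2 | (3R,4S)-cis-3,4-epoxydecan-1-ol | CCCCCC[C@@H]1O[C@@H]1CCO | intermediate
3 | (2S,3R)-2-hexyl-3-(2-iodoethyl)oxirane | CCCCCC[C@@H]1O[C@@H]1CCI | intermediate
4 | 1,5-dimethoxycyclohexa-1,4-diene | COC1=CCC=C(OC)C1 | starting material
5 | 6-lithio-1,5-dimethoxycyclohexa-1,4-diene | [Li]C1C(OC)=CCC=C1OC | intermediate
6 | 6-{2-[(2R,3S)-3-hexyloxiran-2-yl]ethyl}-1,5-dimethoxycyclohexa-1,4-diene | CCCCCC[C@@H]1O[C@@H]1CCC1C(OC)=CCC=C1OC | intermediate
7 | 2-{2-[(2R,3S)-3-hexyloxiran-2-yl]ethyl}-3-hydroxycyclohex-2-en-1-one | CCCCCC[C@@H]1O[C@@H]1CCC1=C(O)CCCC1=O | intermediate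
8 | 2-{2-[(2R,3S)-3-hexyloxiran-2-yl]ethyl}-3-(trimethylsilyloxy)cyclohex-2-en-1-one | CCCCCC[C@@H]1O[C@@H]1CCC1=C(O[Si](C)(C)C)CCCC1=O | intermediate
9 | bridged ketal TMS enol ether (1S,5R,7S; exo-hexyl; C4=C9; OTMS on C9) | CCCCCC[C@@H]1O[C@]23CCCC(O[Si](C)(C)C)=C3CC[C@@H]1O2 | intermediate
10 | bridged ketal enone (1S,5R,7S; C9=O; C3=C4) | CCCCCC[C@@H]1O[C@]23CCCC(=O)C3=CC[C@@H]1O2 | intermediate
11 | 4-hydroxy-6-methyl-2H-pyran-2-one | Cc1cc(O)cc(=O)o1 | starting material
12 | open Michael adduct (3R,4S; pyron-3-yl on C3 anti to the O6–C7 bridge; C9 ketone) | CCCCCC[C@@H]1O[C@]23CCCC(=O)[C@@H]3[C@@H](C[C@@H]1O2)c1c(O)cc(C)oc1=O | intermediate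
13 | 10-deoxytrichopsistide B | CCCCCC[C@@H]1O[C@]23CCC[C@@]4(O)Oc5cc(C)oc(=O)c5[C@H](C[C@@H]1O2)[C@H]34 | intermediate
14 | dipotassium C9=C10 enolate/pyronate of 12 | CCCCCC[C@@H]1O[C@]23CCC=C([O-])[C@@H]3[C@@H](C[C@@H]1O2)c1c([O-])cc(C)oc1=O.[K+].[K+] | intermediate
15 | trichopsistide B (1S,3R,4S,5R,7S,9S,10R in the local numbering) | CCCCCC[C@@H]1O[C@]23CC[C@@H](O)[C@@]4(O)Oc5cc(C)oc(=O)c5[C@H](C[C@@H]1O2)[C@H]34 | target

Total step count: 7. Longest linear sequence: 7 steps (1 → 2 → 3 → 7 → 9 → 10 → 13 → 15).

Steps most likely to fail

Step 4. The silyl triflate may open the epoxide by proton abstraction or hydride shift before the carbonyl oxygen engages. Alternatively O6 may stay silylated, so that the cation is not closed and the sequence stops after the first ring. The fallback sets out from 7 and comes back at 10; it separates the activating group from the epoxide activation. O-Methylation of 7 with TMSCHN2 (toluene–MeOH, 0 °C) should give the isolable methyl vinylogous ester F1. Catalytic BF3·OEt2 in CH2Cl2 at −78 °C, free of base and silicon, should isomerise it through a boron alkoxide that is free to close. This is the same oxirane-to-dioxolane expansion and gives the bridged ketal methyl enol ether F2. DDQ in pH 7-buffered wet CH2Cl2 then abstracts hydride from C3, and water attacks C9 to give 10.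

Step 7. Deprotonation may stray to C4, followed by β-elimination of pyronate or of a ketal oxygen. The pyronate or its methyl group may also be attacked. The fallback sets out from 13 and comes back at 15; it replaces enolate chemistry by enamine catalysis under near-neutral conditions. Proline (L-antipode by analogy with cyclohexanone, matched with the axial preference) and nitrosobenzene in DMSO should aminoxylate the less substituted enamine at C10 to give the 10-anilinooxy derivative F3. Zn/AcOH then cleaves the N–O bond to 15.

Step 6. The addition may be slow at the α-substituted enone. The intermediate enolate may expel O6 or O8 from C5, so that the ketal unravels, and protonation at C4 may stop at the wrong epimer. The fallback sets out from 10 and 11 and comes back at 13; it is a Mukaiyama–Michael addition that never generates a free enolate. Compound 11 is silylated (HMDS, neat, 80 °C) to the silyloxypyrone F4. Catalytic TMSOTf in CH2Cl2 at −78 °C couples it with 10 on the face anti to the bridge, with silyl transfer to the C9 oxygen, to give the C3-pyronyl TMS enol ether F5. Citric acid in aqueous MeOH then desilylates, protonates C4 under equilibrating conditions and lets the hemiketal close to 13.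

Further compounds
F1 | step 4 | 2-{2-[(2R,3S)-3-hexyloxiran-2-yl]ethyl}-3-methoxycyclohex-2-en-1-one | CCCCCC[C@@H]1O[C@@H]1CCC1=C(OC)CCCC1=O
F2 | step 4 | bridged ketal methyl enol ether (as 9, OMe on C9) | CCCCCC[C@@H]1O[C@]23CCCC(OC)=C3CC[C@@H]1O2
F3 | step 7 | (10R)-10-anilinooxy-10-deoxytrichopsistide B | CCCCCC[C@@H]1O[C@]23CC[C@@H](ONc6ccccc6)[C@@]4(O)Oc5cc(C)oc(=O)c5[C@H](C[C@@H]1O2)[C@H]34
F4 | step 6 | 6-methyl-4-(trimethylsilyloxy)-2H-pyran-2-one | Cc1cc(O[Si](C)(C)C)cc(=O)o1
F5 | step 6 | C3-(4-hydroxy-6-methyl-2-oxopyran-3-yl) TMS enol ether (C4=C9, OTMS on C9) | CCCCCC[C@@H]1O[C@]23CCCC(O[Si](C)(C)C)=C3[C@@H](C[C@@H]1O2)c1c(O)cc(C)oc1=O
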